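**Retrosynthetic overview**

1. The target is a 5-hydroxy-3,4,7,8-tetrahydro-2H-chromene-4,7-dione (ring A = cis-2,3-dimethyldihydropyranone, ring B = carbocycle). The last bonds made are C8–prenyl (asymmetric Pd allylation that dearomatises a 7-hydroxychroman-4-one), before it O1–C2 (quinine oxa-Michael) and C4–C4a (Friedel–Crafts tigloylation).
2. Ring B is disconnected at C7–C8 (carbonyl carbon / carbon bearing the cyclobutylmethyl group): 6π electrocyclisation of a dienylketene, assembled in one flask from an aldoketene and two ynol ethers through two [2+2]/4π-opening cycles.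
3. Enabling feature: ring B is a 1,3,5-trioxygenated carbocycle (O on C5, C7, C8a) whose C7 oxygen is a carbonyl next to C8 carrying a CH2-linked group. C7(=O)–C8 therefore maps onto C(=O)=Cα of a monoalkylketene, and C8a–O and C5–O onto the oxygens of two ynol ethers. The ring is built at the phenol oxidation level and C8 is made quaternary afterwards.
4. Fragments: the ketene comes from (+)-α-pinene via the diazoketone of cis-pinonic acid (photochemical Wolff; both cyclobutane stereocentres from the chiral pool; acetyl → isopropenyl only after the acidic steps). The siloxyalkyne carries the propyl-bearing stereocentre (Evans alkylation, Kowalski homologation). The third component is tert-butoxyacetylene.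
5. Ring order: cyclobutane (chiral pool) → two transient cyclobutenones → ring B (step 8) → temporary lactone ring masking the C7 oxygen and the acid → ring A → dearomatisation at C8.

Key step: step 8

Assumption (sense of the two catalyst-controlled steps): (−)-quinine is taken to give the (2R,3S)-cis-chromanone and the (R,R)-Trost ligand to give 8R; quinidine or the (S,S)-ligand would be used if a model shows the opposite sense. TIPS = tri(propan-2-yl)silyl.

**Route**

Step 1
Reactants: 1 (1R,5R)-(+)-α-pinene
Product: 2 cis-pinonic acid [2-((1S,3S)-3-acetyl-2,2-dimethylcyclobutyl)acetic acid]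
Conditions: RuCl3 (2 mol %), NaIO4 (4.1 equiv), EtOAc/MeCN/H2O, 0 °C → rt
Reagents that add atoms: sodium periodate [Na+].[O-]I(=O)(=O)=O; water O
Why: Ruthenium tetroxide generated in situ cleaves the only C=C bond (oxidative alkene cleavage) to the keto acid, and the two bridgehead carbons of 1 become the cis ring stereocentres of 2 unchanged, so the cyclobutane configuration comes from the chiral pool.

Step 2
Reactants: 2 cis-pinonic acid
Product: 4 1-[(1S,3S)-3-acetyl-2,2-dimethylcyclobutyl]-3-diazopropan-2-one, via acid chloride 3 (not isolated)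
Conditions: (COCl)2, DMF (cat.), CH2Cl2, 0 °C → rt, evaporate; then CH2N2 (3 equiv), Et2O, 0 °C
Reagents that add atoms: diazomethane C=[N+]=[N-]
Why: Acylation of diazomethane by the acid chloride (first half of an Arndt–Eistert sequence) gives the diazomethyl ketone, a second equivalent of diazomethane scavenging HCl, and neither the methyl ketone nor the ring stereocentres react under these neutral conditions.

Step 3
Reactants: 5 trichloroethylene
Product: 8 tert-butoxyacetylene, via dichlorovinyl ether 6 (not isolated), via lithium tert-butoxyacetylide 7 (not isolated)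
Conditions: t-BuOK, THF, −78 °C → rt; then n-BuLi (2.3 equiv), −78 → −40 °C; MeOH; distilled as a THF/pentane solution
Reagents that add atoms: potassium tert-butoxide CC(C)(C)[O-].[K+]
Why: tert-Butoxide adds to dichloroacetylene formed in situ from trichloroethylene, and n-BuLi then effects dehydrochlorination and chlorine–lithium exchange, protonation giving the alkynyl ether (standard alkoxyacetylene synthesis by elimination).

Step 4
Reactants: 9 (4R)-4-benzyl-1,3-oxazolidin-2-one
Product: 10 (4R)-4-benzyl-3-pentanoyl-1,3-oxazolidin-2-one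
Conditions: n-BuLi, THF, −78 °C; pentanoyl chloride, −78 → 0 °C
Reagents that add atoms: pentanoyl chloride CCCCC(Cl)=O
Why: N-acylation of the lithiated oxazolidinone installs the Evans auxiliary on the pentanoyl unit.

Step 5
Reactants: 10 (4R)-4-benzyl-3-pentanoyl-1,3-oxazolidin-2-one
Product: 11 tert-butyl (3S)-3-{[(4R)-4-benzyl-2-oxo-1,3-oxazolidin-3-yl]carbonyl}hexanoate
Conditions: NaN(SiMe3)2, THF, −78 °C; BrCH2CO2t-Bu, −78 → −40 °C
Reagents that add atoms: tert-butyl bromoacetate CC(C)(C)OC(=O)CBr
Why: Evans asymmetric alkylation: the chelated (Z)-sodium enolate is alkylated on the face opposite the benzyl group, which sets the future hexanoic acid C3 stereocentre as S.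

Step 6
Reactants: 11 alkylated imide
Product: 12 4-tert-butyl 1-methyl (2S)-2-propylbutanedioate
Conditions: MeMgBr (1.3 equiv) added to MeOH, then 11, CH2Cl2/MeOH, 0 °C
Reagents that add atoms: methanol CO (delivered as methoxymagnesium bromide)
Why: Methoxymagnesium bromide cleaves the imide selectively at the exocyclic carbonyl (transesterification) without epimerising the α-centre and leaves the hindered tert-butyl ester intact.

Step 7
Reactants: 12 4-tert-butyl 1-methyl (2S)-2-propylbutanedioate
Product: 14 tert-butyl (3S)-3-propyl-5-{[tri(propan-2-yl)silyl]oxy}pent-4-ynoate, via lithium ynolate 13 (not isolated)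
Conditions: CH2Br2, lithium 2,2,6,6-tetramethylpiperidide, THF, −78 °C; then LiN(SiMe3)2; then n-BuLi, −78 °C → rt; then TIPSCl, −78 °C → rt
Reagents that add atoms: dibromomethane BrCBr; chlorotri(propan-2-yl)silane CC(C)[Si](Cl)(C(C)C)C(C)C
Why: Kowalski ester homologation: dibromomethyllithium adds only to the methyl ester, the bromoketone enolate rearranges after bromine–lithium exchange to ynolate 13 (1,2-shift of the stereogenic carbon with retention), and the bulky silyl chloride traps it on oxygen.

Step 8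
Reactants: 4 diazoketone; 8 tert-butoxyacetylene; 14 siloxyalkyne
Product: 21 tert-butyl (3S)-3-[3-{[(1S,3S)-3-acetyl-2,2-dimethylcyclobutyl]methyl}-4-tert-butoxy-2-hydroxy-6-{[tri(propan-2-yl)silyl]oxy}phenyl]hexanoate, via aldoketene 15 (not isolated), via tert-butoxycyclobutenone 16 (not isolated), via vinylketene 17 (not isolated), via vinylcyclobutenone 18 (not isolated), via dienylketene 19 (not isolated), via cyclohexadienone 20 (not isolated)
Conditions: 4 + 8 (3 equiv), CH2Cl2 (0.02 M), 365 nm LEDs, 10 °C; volatiles removed at 20 °C; then 14 (1.3 equiv), toluene, 80 °C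
Reagents that add atoms: none
Why: Photochemical Wolff rearrangement of 4 gives aldoketene 15, whose [2+2] cycloaddition with 8 gives the strained cyclobutenone 16; on heating, conrotatory 4π opening gives vinylketene 17, [2+2] cycloaddition with 14 gives vinylcyclobutenone 18, a second 4π opening gives dienylketene 19, and 6π electrocyclisation joins the ketene carbon to the terminal CH carbon that bears the cyclobutylmethyl group, giving cyclohexadienone 20, which tautomerises to phenol 21. The closest known reaction type is the Danheiser benzannulation of a cyclobutenone with a siloxyalkyne, here preceded in the same flask by a Wolff rearrangement and a ketene–alkoxyalkyne cycloaddition. The two four-membered rings are closed by [2+2] cycloaddition and reopened by 4π electrocyclic cleavage, and the six-membered carbocycle is closed by disrotatory 6π electrocyclisation. No permanent stereocentre is created, since the sp3 ring carbons of 16, 18 and 20 are erased by ring opening or aromatisation and the existing stereocentres are remote and untouched. The step needs regiocontrol in both cycloadditions, secured by the polarisation of the ynol ethers (their nucleophilic β-carbon bonds to the ketene carbonyl carbon), which places the three oxygens 1,3,5 and the two carbon substituents on either side of the phenol. It also needs the two alkynes to enter in the right order, secured by irradiating at a wavelength absorbed only by the diazoketone and by removing excess 8 before 14 is added.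

Step 9
Reactants: 21 phenol
Product: 22 (4S)-8-{[(1S,3S)-3-acetyl-2,2-dimethylcyclobutyl]methyl}-7-hydroxy-4-propyl-5-{[tri(propan-2-yl)silyl]oxy}-3,4-dihydro-2H-chromen-2-one
Conditions: TFA/CH2Cl2 (1:4), 0 °C → rt, argon sparge
Reagents that add atoms: none
Why: Acidolysis removes both tert-butyl groups (aryl ether and ester) and the liberated acid lactonises onto the only phenol ortho to the side chain (acid-catalysed lactonisation), which masks that phenol and the carboxyl group, while the silyl ether, the acetylcyclobutane and all stereocentres are stable to acid.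

Step 10
Reactants: 22 lactone phenol
Product: 23 (4S)-8-{[(1S,3S)-3-acetyl-2,2-dimethylcyclobutyl]methyl}-7-hydroxy-6-[(2E)-2-methylbut-2-enoyl]-4-propyl-5-{[tri(propan-2-yl)silyl]oxy}-3,4-dihydro-2H-chromen-2-one
Conditions: (E)-2-methylbut-2-enoyl chloride (1.5 equiv), TiCl4 (2.2 equiv), CH2Cl2, −40 → 0 °C
Reagents that add atoms: (E)-2-methylbut-2-enoyl chloride C/C=C(\C)C(Cl)=O
Why: Lewis-acid ortho-acylation (Friedel–Crafts/Fries type) of the titanium phenoxide places the tigloyl group on the single unsubstituted ring carbon, next to the free hydroxyl that must later close ring A.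

Step 11
Reactants: 23 tigloyl ketone
Product: 24 (4S)-8-{[(1S,3R)-2,2-dimethyl-3-(prop-1-en-2-yl)cyclobutyl]methyl}-7-hydroxy-6-[(2E)-2-methylbut-2-enoyl]-4-propyl-5-{[tri(propan-2-yl)silyl]oxy}-3,4-dihydro-2H-chromen-2-one
Conditions: Zn, CH2Br2, TiCl4 (Lombardo reagent, preformed at 0 °C), THF/CH2Cl2, 0 °C → rt
Reagents that add atoms: dibromomethane BrCBr
Why: Lombardo methylenation converts the unhindered methyl ketone into the isopropenyl group under non-basic conditions that do not epimerise the adjacent ring stereocentre, the chelated conjugated aryl ketone and the lactone being much less reactive; it is placed after steps 9 and 10 because the isopropenylcyclobutane would not survive their acid.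

Step 12
Reactants: 24 tigloyl phenol
Product: 25 lactone-bridged (2R,3S)-cis-2,3-dimethylchroman-4-one (ring A closed onto the 7-oxygen of 24; 5-OTIPS; full description in the compound list)
Conditions: (−)-quinine (0.3 equiv), chlorobenzene, 15 °C
Reagents that add atoms: none
Why: Alkaloid-catalysed intramolecular oxa-Michael addition of the only free phenol to the tigloyl group closes ring A (6-endo-trig), quinine fixing the face of C–O bond formation (2R) and kinetic protonation of the enol anti to the new 2-methyl group giving the cis 3S centre.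

Step 13
Reactants: 25 lactone-bridged chromanone
Product: 26 methyl (3S)-3-[(2R,3S)-7-hydroxy-2,3-dimethyl-8-{[(1S,3R)-2,2-dimethyl-3-(prop-1-en-2-yl)cyclobutyl]methyl}-4-oxo-5-{[tri(propan-2-yl)silyl]oxy}-3,4-dihydro-2H-chromen-6-yl]hexanoate
Conditions: Et3N (3 equiv), MeOH, 0 °C → rt
Reagents that add atoms: methanol CO
Why: Amine-catalysed methanolysis of the activated aryl lactone (transesterification) frees the 7-hydroxyl needed as the nucleophile of the next step and gives the methyl ester, under conditions too weakly basic to enolise the cis-chromanone.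

Step 14
Reactants: 26 7-hydroxychromanone methyl ester
Product: 27 methyl (3S)-3-[(2R,3S,8R)-2,3-dimethyl-8-(3-methylbut-2-en-1-yl)-8-{[(1S,3R)-2,2-dimethyl-3-(prop-1-en-2-yl)cyclobutyl]methyl}-4,7-dioxo-5-{[tri(propan-2-yl)silyl]oxy}-3,4,7,8-tetrahydro-2H-chromen-6-yl]hexanoate
Conditions: prenyl acetate (1.5 equiv), Pd2(dba)3·CHCl3 (2.5 mol %), (R,R)-DACH-phenyl Trost ligand (7.5 mol %), Cs2CO3 (1.1 equiv), toluene, 0 °C → rt
Reagents that add atoms: 3-methylbut-2-en-1-yl acetate CC(C)=CCOC(C)=O
Why: Tsuji–Trost asymmetric allylic alkylation run as a dearomatisation: the caesium phenoxide attacks the π-prenyl complex of divalent palladium at its unsubstituted terminus through the ortho carbon that carries the primary cyclobutylmethyl group rather than the α-branched one, O-prenylation being reversible, and the chiral ligand selects the face of the flat ring so that C8 becomes R.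

Step 15
Reactants: 27 silyl dienol ether methyl ester
Product: 28 (3S)-3-[(2R,3S,8R)-5-hydroxy-2,3-dimethyl-8-(3-methylbut-2-en-1-yl)-8-{[(1S,3R)-2,2-dimethyl-3-(prop-1-en-2-yl)cyclobutyl]methyl}-4,7-dioxo-3,4,7,8-tetrahydro-2H-chromen-6-yl]hexanoic acid (CNP0364345.1)
Conditions: LiOH·H2O (5 equiv), THF/MeOH/H2O, 0 °C → rt; then cold 1 M HCl to pH 4
Reagents that add atoms: lithium hydroxide [Li+].[OH-]
Why: Hydroxide cleaves the silyl dienol ether and saponifies the methyl ester, the resulting delocalised triketone enolate protecting ring A against epimerisation or retro-Michael opening, and mild acidification gives 28.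

**Compound list**

1 | (1R,5R)-(+)-α-pinene | CC1=CC[C@@H]2C[C@H]1C2(C)C | starting material
2 | cis-pinonic acid, 2-[(1S,3S)-3-acetyl-2,2-dimethylcyclobutyl]acetic acid | CC(=O)[C@H]1C[C@@H](CC(=O)O)C1(C)C | intermediate
3 | 2-[(1S,3S)-3-acetyl-2,2-dimethylcyclobutyl]acetyl chloride | CC(=O)[C@H]1C[C@@H](CC(=O)Cl)C1(C)C | intermediate
4 | 1-[(1S,3S)-3-acetyl-2,2-dimethylcyclobutyl]-3-diazopropan-2-one | CC(=O)[C@H]1C[C@@H](CC(=O)C=[N+]=[N-])C1(C)C | intermediate
5 | trichloroethylene | ClC=C(Cl)Cl | starting material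
6 | tert-butyl (E)-1,2-dichlorovinyl ether | CC(C)(C)O/C(Cl)=C\Cl | intermediate
7 | lithium tert-butoxyacetylide | CC(C)(C)OC#C[Li] | intermediate
8 | tert-butoxyacetylene | CC(C)(C)OC#C | intermediate
9 | (4R)-4-benzyl-1,3-oxazolidin-2-one | O=C1N[C@H](Cc2ccccc2)CO1 | starting material
10 | (4R)-4-benzyl-3-pentanoyl-1,3-oxazolidin-2-one | CCCCC(=O)N1[C@H](Cc2ccccc2)COC1=O | intermediate
11 | tert-butyl (3S)-3-{[(4R)-4-benzyl-2-oxo-1,3-oxazolidin-3-yl]carbonyl}hexanoate | CCC[C@@H](CC(=O)OC(C)(C)C)C(=O)N1[C@H](Cc2ccccc2)COC1=O | intermediate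
12 | 4-tert-butyl 1-methyl (2S)-2-propylbutanedioate | CCC[C@@H](CC(=O)OC(C)(C)C)C(=O)OC | intermediate
13 | lithium ynolate of the homologated ester (lithium (3S)-5-tert-butoxy-5-oxo-3-propylpent-1-yn-1-olate) | CCC[C@@H](CC(=O)OC(C)(C)C)C#C[O-].[Li+] | intermediate
14 | tert-butyl (3S)-3-propyl-5-{[tri(propan-2-yl)silyl]oxy}pent-4-ynoate | CCC[C@@H](CC(=O)OC(C)(C)C)C#CO[Si](C(C)C)(C(C)C)C(C)C | intermediate
15 | aldoketene: the cis-(3-acetyl-2,2-dimethylcyclobutyl)methyl group of 2 (ring configuration unchanged) on CH=C=O | CC(=O)[C@H]1C[C@@H](CC=C=O)C1(C)C | intermediate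
16 | 3-tert-butoxy-4-[(cis-3-acetyl-2,2-dimethylcyclobutyl)methyl]cyclobut-2-en-1-one (ring configuration of 2; both epimers at the cyclobutenone CH) | CC(=O)[C@H]1C[C@@H](CC2C(=O)C=C2OC(C)(C)C)C1(C)C | intermediate
17 | vinylketene: (Z)-3-tert-butoxy-5-(cyclobutyl of 2)penta-1,3-dien-1-one | CC(=O)[C@H]1C[C@@H](C/C=C(\OC(C)(C)C)C=C=O)C1(C)C | intermediate
18 | 4-vinylcyclobutenone: 2-[(S)-1-tert-butoxy-1-oxohexan-3-yl]-3-(TIPS-oxy)cyclobut-2-en-1-one carrying at C4 the (Z)-1-tert-butoxy-3-(cyclobutyl of 2)prop-1-enyl group | CC(=O)[C@H]1C[C@@H](C/C=C(\OC(C)(C)C)C2C(=O)C(=C2O[Si](C(C)C)(C(C)C)C(C)C)[C@@H](CCC)CC(=O)OC(C)(C)C)C1(C)C | intermediate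
19 | dienylketene: ketene carbon on the carbon bearing the hexanoate side chain, then C(OTIPS)=CH–C(Ot-Bu)=CH–CH2–(cyclobutyl of 2) | CC(=O)[C@H]1C[C@@H](C/C=C(\OC(C)(C)C)/C=C(O[Si](C(C)C)(C(C)C)C(C)C)\C(=C=O)[C@@H](CCC)CC(=O)OC(C)(C)C)C1(C)C | intermediate
20 | cyclohexa-2,4-dien-1-one tautomer of 21 (sp3 CH bears the cyclobutylmethyl group; both epimers) | CC(=O)[C@H]1C[C@@H](CC2C(=O)C([C@@H](CCC)CC(=O)OC(C)(C)C)=C(O[Si](C(C)C)(C(C)C)C(C)C)C=C2OC(C)(C)C)C1(C)C | intermediate
21 | tert-butyl (3S)-3-[3-{[(1S,3S)-3-acetyl-2,2-dimethylcyclobutyl]methyl}-4-tert-butoxy-2-hydroxy-6-(TIPS-oxy)phenyl]hexanoate | CC(=O)[C@H]1C[C@@H](Cc2c(O)c([C@@H](CCC)CC(=O)OC(C)(C)C)c(O[Si](C(C)C)(C(C)C)C(C)C)cc2OC(C)(C)C)C1(C)C | intermediate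
22 | (4S)-8-{[(1S,3S)-3-acetyl-2,2-dimethylcyclobutyl]methyl}-7-hydroxy-4-propyl-5-(TIPS-oxy)-3,4-dihydro-2H-chromen-2-one | CC(=O)[C@H]1C[C@@H](Cc2c(O)cc(O[Si](C(C)C)(C(C)C)C(C)C)c3c2OC(=O)C[C@@H]3CCC)C1(C)C | intermediate
23 | (4S)-8-{[(1S,3S)-3-acetyl-2,2-dimethylcyclobutyl]methyl}-7-hydroxy-6-[(2E)-2-methylbut-2-enoyl]-4-propyl-5-(TIPS-oxy)-3,4-dihydro-2H-chromen-2-one | CC(=O)[C@H]1C[C@@H](Cc2c(O)c(C(=O)/C(C)=C/C)c(O[Si](C(C)C)(C(C)C)C(C)C)c3c2OC(=O)C[C@@H]3CCC)C1(C)C | intermediate
24 | (4S)-8-{[(1S,3R)-2,2-dimethyl-3-(prop-1-en-2-yl)cyclobutyl]methyl}-7-hydroxy-6-[(2E)-2-methylbut-2-enoyl]-4-propyl-5-(TIPS-oxy)-3,4-dihydro-2H-chromen-2-one | C=C(C)[C@H]1C[C@@H](Cc2c(O)c(C(=O)/C(C)=C/C)c(O[Si](C(C)C)(C(C)C)C(C)C)c3c2OC(=O)C[C@@H]3CCC)C1(C)C | intermediate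
25 | (2R,3S)-2,3-dimethyl-2,3-dihydro-4H-chromen-4-one with OTIPS at C5, the [(1S,3R)-2,2-dimethyl-3-(prop-1-en-2-yl)cyclobutyl]methyl group at C8 and a lactone bridge C6–CH(n-Pr)–CH2–C(=O)–O–C7, S at the CH(n-Pr) carbon | C=C(C)[C@H]1C[C@@H](Cc2c3O[C@H](C)[C@H](C)C(=O)c3c(O[Si](C(C)C)(C(C)C)C(C)C)c3c2OC(=O)C[C@@H]3CCC)C1(C)C | intermediate
26 | methyl (3S)-3-[(2R,3S)-7-hydroxy-2,3-dimethyl-8-{[(1S,3R)-2,2-dimethyl-3-(prop-1-en-2-yl)cyclobutyl]methyl}-4-oxo-5-(TIPS-oxy)-3,4-dihydro-2H-chromen-6-yl]hexanoate | C=C(C)[C@H]1C[C@@H](Cc2c3O[C@H](C)[C@H](C)C(=O)c3c(O[Si](C(C)C)(C(C)C)C(C)C)c([C@@H](CCC)CC(=O)OC)c2O)C1(C)C | intermediate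
27 | methyl (3S)-3-[(2R,3S,8R)-2,3-dimethyl-8-(3-methylbut-2-en-1-yl)-8-{[(1S,3R)-2,2-dimethyl-3-(prop-1-en-2-yl)cyclobutyl]methyl}-4,7-dioxo-5-(TIPS-oxy)-3,4,7,8-tetrahydro-2H-chromen-6-yl]hexanoate | C=C(C)[C@H]1C[C@@H](C[C@@]2(CC=C(C)C)C(=O)C([C@@H](CCC)CC(=O)OC)=C(O[Si](C(C)C)(C(C)C)C(C)C)C3=C2O[C@H](C)[C@H](C)C3=O)C1(C)C | intermediate
28 | (3S)-3-[(2R,3S,8R)-5-hydroxy-2,3-dimethyl-8-(3-methylbut-2-en-1-yl)-8-{[(1S,3R)-2,2-dimethyl-3-(prop-1-en-2-yl)cyclobutyl]methyl}-4,7-dioxo-3,4,7,8-tetrahydro-2H-chromen-6-yl]hexanoic acid | C=C(C)[C@H]1C[C@@H](C[C@@]2(CC=C(C)C)C(=O)C([C@@H](CCC)CC(=O)O)=C(O)C3=C2O[C@H](C)[C@H](C)C3=O)C1(C)C | target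

**Step count and risks**

Total steps: 15. Longest linear sequence: 12 steps (steps 4–7, then 8–15).

Most likely to fail, in this order:

1. Step 14 (dearomative prenylation). The catalyst may discriminate the two faces of the planar phenoxide poorly, C-prenylation may occur at the other ortho carbon (C6), or the O-prenyl ether may accumulate. The fallback replaces catalyst control by chirality transfer and sets out from 26. Mitsunobu etherification of the 7-hydroxyl with (S)-but-3-en-2-ol (PPh3, DIAD; inversion) gives the aryl (R)-but-3-en-2-yl ether F1. Aromatic Claisen rearrangement (toluene, 100 °C, or Eu(fod)3) through the chair transition state with the methyl group equatorial delivers the allyl unit to one face of C8 and gives the 8R (E)-but-2-enyl dienone F2. Cross-metathesis with 2-methylbut-2-ene (second-generation Grubbs catalyst RuCl2(=CHPh)(PCy3)(H2IMes), CH2Cl2, 40 °C) converts the butenyl into the prenyl group and returns to the route at 27.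

2. Step 8 (three-component benzannulation). The aldoketene may dimerise before it meets 8, vinylketene 17 may be captured by residual 8 or by the product phenol, or the vinylogous tert-butyl ester may lose isobutene on heating. The fallback generates the ketene without light and separates the two stages; it sets out from 4. Silver-benzoate-catalysed Wolff rearrangement (AgO2CPh, Et3N, aqueous dioxane) gives the homologous acid F3, and (COCl)2 gives the acid chloride F4. Slow addition of Et3N to F4 and 8 in CH2Cl2 forms the ketene by dehydrochlorination and gives cyclobutenone 16, which is now isolated and purified. Heating 16 with 14 in toluene at 80 °C (two-flask Danheiser benzannulation) returns to the route at 21.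

3. Step 10 (C-acylation). The Lewis acid may cleave the 5-silyl ether or trigger premature, uncatalysed ring closure of the tigloyl phenol, or acylation between two ortho oxygen substituents may be sluggish. The fallback avoids any Lewis acid and sets out from 22. O-acylation of the 7-hydroxyl (tigloyl chloride, Et3N, DMAP, CH2Cl2, 0 °C) gives the aryl tiglate F5. Photo-Fries rearrangement (300 nm, MeCN, rt; radical-pair 1,3-acyl shift to the only free ortho carbon) returns to the route at 23.

Further compounds
F1 | step 14 | methyl (3S)-3-[(2R,3S)-7-{[(2R)-but-3-en-2-yl]oxy}-2,3-dimethyl-8-{[(1S,3R)-2,2-dimethyl-3-(prop-1-en-2-yl)cyclobutyl]methyl}-4-oxo-5-(TIPS-oxy)-3,4-dihydro-2H-chromen-6-yl]hexanoate | C=C(C)[C@H]1C[C@@H](Cc2c3O[C@H](C)[C@H](C)C(=O)c3c(O[Si](C(C)C)(C(C)C)C(C)C)c([C@@H](CCC)CC(=O)OC)c2O[C@H](C)C=C)C1(C)C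
F2 | step 14 | analogue of 27 with an (E)-but-2-en-1-yl group in place of the prenyl group at C8 (8R) | C=C(C)[C@H]1C[C@@H](C[C@@]2(C/C=C/C)C(=O)C([C@@H](CCC)CC(=O)OC)=C(O[Si](C(C)C)(C(C)C)C(C)C)C3=C2O[C@H](C)[C@H](C)C3=O)C1(C)C
F3 | step 8 | 3-(cis-3-acetyl-2,2-dimethylcyclobutyl)propanoic acid, homologue of 2 with unchanged ring configuration | CC(=O)[C@H]1C[C@@H](CCC(=O)O)C1(C)C
F4 | step 8 | 3-(cis-3-acetyl-2,2-dimethylcyclobutyl)propanoyl chloride, ring configuration of 2 | CC(=O)[C@H]1C[C@@H](CCC(=O)Cl)C1(C)C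
F5 | step 10 | 7-O-[(2E)-2-methylbut-2-enoyl] ester of 22 | CC(=O)[C@H]1C[C@@H](Cc2c(OC(=O)/C(C)=C/C)cc(O[Si](C(C)C)(C(C)C)C(C)C)c3c2OC(=O)C[C@@H]3CCC)C1(C)C
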